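**Retrosynthetic overview**
1. Target ⇐ lipase-mediated alcoholysis of the two aryl acetates of the 7,4'-di-O-acetate (neutral final unmasking).
2. Three prenyl groups ⇐ threefold cross-metathesis of C-allyl groups with 2-methylbut-2-ene on that diacetate; the acid-stable allyl groups are carried through the acid step.
3. Ring C (the only ring formed; rings A and B are bought as arenes) ⇐ acid-triggered 6-exo opening of a trans-(2R,3S)-epoxy ketone by the unmasked ortho-phenol; epoxide ⇐ catalytic asymmetric nucleophilic epoxidation of the MOM-protected triallyl (E)-chalcone (both stereocentres set here).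
4. Chalcone ⇐ Claisen–Schmidt condensation of a ring A acetophenone with a ring B aldehyde.
5. Ring A ketone ⇐ 2,4-dihydroxyacetophenone (O-allylation, Claisen rearrangement); ring B aldehyde ⇐ 3,5-dibromo-4-hydroxybenzaldehyde (double Stille allylation).

Assumption: compounds 1, 3, 5 and 6, (S)-BINOL, the second-generation Grubbs catalyst and the immobilised lipase are taken as catalogue items.

**Route**

Step 1
Reactants: 1 3,5-dibromo-4-hydroxybenzaldehyde
Product: 2 3,5-dibromo-4-(methoxymethoxy)benzaldehyde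
Conditions: MOMCl, NaH, DMF, 0 °C to rt
Reagents that add atoms: chloromethyl methyl ether COCCl
Why: Williamson-type O-alkylation of the acidic phenoxide (the aldehyde is non-enolisable) gives a MOM acetal that survives the later cross-coupling, hydroxide and peroxide steps.

Step 2
Reactants: 2 3,5-dibromo-4-(methoxymethoxy)benzaldehyde, 3 tributyl(prop-2-en-1-yl)stannane
Product: 4 4-(methoxymethoxy)-3,5-di(prop-2-en-1-yl)benzaldehyde
Conditions: 3 (2.5 equiv), Pd(PPh3)4 (10 mol%), DMF, 90 °C
Reagents that add atoms: none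
Why: Twofold Stille cross-coupling (oxidative addition of zerovalent palladium into each Ar–Br bond, transmetalation, reductive elimination) installs both allyl groups under neutral conditions that tolerate the aldehyde and the MOM ether.

Step 3
Reactants: 5 1-(2,4-dihydroxyphenyl)ethan-1-one, 6 3-bromoprop-1-ene
Product: 7 1-[2-hydroxy-4-(prop-2-en-1-yloxy)phenyl]ethan-1-one
Conditions: 6 (1.1 equiv), K2CO3, acetone, reflux
Reagents that add atoms: none
Why: Williamson O-alkylation is selective for the 4-hydroxyl because the 2-hydroxyl is held in a hydrogen bond to the acetyl carbonyl and is far less nucleophilic.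

Step 4
Reactants: 7 1-[2-hydroxy-4-(prop-2-en-1-yloxy)phenyl]ethan-1-one
Product: 8 1-[2,4-dihydroxy-3-(prop-2-en-1-yl)phenyl]ethan-1-one
Conditions: N,N-diethylaniline, 200 °C, Ar, 6 h
Reagents that add atoms: none
Why: Aromatic Claisen rearrangement ([3,3]-sigmatropic shift, then tautomerisation) delivers the allyl group mainly to C3, between the two oxygens, because the chelated ortho-hydroxy ketone fixes double-bond character in the C3–C4 bond; the minor 5-allyl isomer is removed by crystallisation.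

Step 5
Reactants: 8 1-[2,4-dihydroxy-3-(prop-2-en-1-yl)phenyl]ethan-1-one
Product: 9 1-[2,4-bis(methoxymethoxy)-3-(prop-2-en-1-yl)phenyl]ethan-1-one
Conditions: MOMCl (3 equiv), NaH (2.5 equiv), DMF, 0 °C to rt
Reagents that add atoms: chloromethyl methyl ether COCCl
Why: Double Williamson-type O-alkylation of both phenoxides, including the chelated one, masks the ortho-phenol so that it cannot cyclise during the condensation and epoxidation.

Step 6
Reactants: 9 1-[2,4-bis(methoxymethoxy)-3-(prop-2-en-1-yl)phenyl]ethan-1-one, 4 4-(methoxymethoxy)-3,5-di(prop-2-en-1-yl)benzaldehyde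
Product: 10 (2E)-1-[2,4-bis(methoxymethoxy)-3-(prop-2-en-1-yl)phenyl]-3-[4-(methoxymethoxy)-3,5-di(prop-2-en-1-yl)phenyl]prop-2-en-1-one
Conditions: KOH, EtOH–H2O, rt, 24–48 h
Reagents that add atoms: none
Why: Claisen–Schmidt condensation (aldol addition, then E1cB dehydration) gives the thermodynamic (E)-enone; MOM ethers and aryl-allyl groups are inert to hydroxide at room temperature.

Step 7
Reactants: 10 (2E)-1-[2,4-bis(methoxymethoxy)-3-(prop-2-en-1-yl)phenyl]-3-[4-(methoxymethoxy)-3,5-di(prop-2-en-1-yl)phenyl]prop-2-en-1-one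
Product: 11 [(2R,3S)-3-[4-(methoxymethoxy)-3,5-di(prop-2-en-1-yl)phenyl]oxiran-2-yl][2,4-bis(methoxymethoxy)-3-(prop-2-en-1-yl)phenyl]methanone
Conditions: La(O-i-Pr)3 (10 mol%), (S)-BINOL (10 mol%), Ph3As=O (10 mol%), t-BuOOH (decane), 4 Å MS, THF, rt
Reagents that add atoms: tert-butyl hydroperoxide CC(C)(C)OO
Why: Catalytic asymmetric nucleophilic (Weitz–Scheffer-type) epoxidation with a lanthanum–BINOL peroxide attacks only the electron-poor enone and leaves the three allyl alkenes untouched, and the (S)-BINOL complex delivers the peroxide to one enone face to set both stereocentres as the trans-(2R,3S)-epoxide (the (R)-ligand gives the mirror-image chalcone oxide series; about 90–95% ee expected).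

Step 8
Reactants: 11 [(2R,3S)-3-[4-(methoxymethoxy)-3,5-di(prop-2-en-1-yl)phenyl]oxiran-2-yl][2,4-bis(methoxymethoxy)-3-(prop-2-en-1-yl)phenyl]methanone
Product: 14 (2R,3R)-3,7-dihydroxy-2-[4-hydroxy-3,5-di(prop-2-en-1-yl)phenyl]-8-(prop-2-en-1-yl)-2,3-dihydro-4H-chromen-4-one, via ortho-phenol epoxy ketone 12 (not isolated), via bis-MOM dihydroflavonol 13 (not isolated)
Conditions: HCl (conc., about 10 equiv), MeOH–THF, 45 °C, Ar; extractive work-up, crude carried on
Reagents that add atoms: none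
Why: Acid methanolysis removes the carbonyl-chelated ortho-MOM first, the freed phenol opens the epoxide at the benzylic carbon (6-exo-tet, inversion, giving C2 R trans to the untouched C3 carbinol R, and any ionisation at C2 still funnels to the diequatorial trans isomer), and the two remaining MOM acetals are then transacetalised to dimethoxymethane; the allyl groups, unlike prenyl groups, do not cyclise onto the neighbouring phenols under protic acid.

Step 9
Reactants: 14 (2R,3R)-3,7-dihydroxy-2-[4-hydroxy-3,5-di(prop-2-en-1-yl)phenyl]-8-(prop-2-en-1-yl)-2,3-dihydro-4H-chromen-4-one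
Product: 15 (2R,3R)-7-acetoxy-2-[4-acetoxy-3,5-di(prop-2-en-1-yl)phenyl]-3-hydroxy-8-(prop-2-en-1-yl)-2,3-dihydro-4H-chromen-4-one
Conditions: Ac2O (2.4 equiv), Et3N (3 equiv), CH2Cl2, 0 °C
Reagents that add atoms: acetic anhydride CC(=O)OC(C)=O
Why: Phenoxide-selective O-acetylation (the hydrogen-bonded secondary C3-OH reacts far more slowly without DMAP) masks the two phenols, which would otherwise coordinate ruthenium and promote allyl isomerisation in the metathesis, and gives a neutral diester that can be chromatographed free of the minor cis-epimer; no stereocentre is touched.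

Step 10
Reactants: 15 (2R,3R)-7-acetoxy-2-[4-acetoxy-3,5-di(prop-2-en-1-yl)phenyl]-3-hydroxy-8-(prop-2-en-1-yl)-2,3-dihydro-4H-chromen-4-one
Product: 16 (2R,3R)-7-acetoxy-2-[4-acetoxy-3,5-bis(3-methylbut-2-en-1-yl)phenyl]-3-hydroxy-8-(3-methylbut-2-en-1-yl)-2,3-dihydro-4H-chromen-4-one
Conditions: second-generation Grubbs catalyst RuCl2(=CHPh)(H2IMes)(PCy3) (10 mol%, two portions), 2-methylbut-2-ene–CH2Cl2 (1:1), 40 °C, sealed vessel, 12–24 h
Reagents that add atoms: 2-methylbut-2-ene CC=C(C)C
Why: Threefold olefin cross-metathesis of the terminal allyl alkenes with a large excess of 2-methylbut-2-ene converts each allyl group into a prenyl group with loss of propene under neutral conditions that leave the aryl acetates, the α-ketol and both stereocentres untouched; the diacetate can be recrystallised here to remove residual minor enantiomer.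

Step 11
Reactants: 16 (2R,3R)-7-acetoxy-2-[4-acetoxy-3,5-bis(3-methylbut-2-en-1-yl)phenyl]-3-hydroxy-8-(3-methylbut-2-en-1-yl)-2,3-dihydro-4H-chromen-4-one
Product: 17 (2R,3R)-3,7-dihydroxy-2-[4-hydroxy-3,5-bis(3-methylbut-2-en-1-yl)phenyl]-8-(3-methylbut-2-en-1-yl)-2,3-dihydro-4H-chromen-4-one
Conditions: immobilised Burkholderia cepacia lipase, n-BuOH (10 equiv), THF, 40 °C
Reagents that add atoms: none
Why: Lipase-catalysed transesterification to n-butanol (serine-hydrolase acyl-enzyme mechanism) cleaves the 7- and 4'-aryl acetates at neutral pH, so the base-labile chromanone (C2 epimerisation by ring opening, air oxidation to the flavonol) and the acid-labile ortho-prenylphenols never meet base or acid; both stereocentres are untouched.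

**Compound list**
1 | 3,5-dibromo-4-hydroxybenzaldehyde | O=Cc1cc(Br)c(O)c(Br)c1 | starting material
2 | 3,5-dibromo-4-(methoxymethoxy)benzaldehyde | COCOc1c(Br)cc(C=O)cc1Br | intermediate
3 | tributyl(prop-2-en-1-yl)stannane (allyltributylstannane) | CCCC[Sn](CCCC)(CCCC)CC=C | starting material
4 | 4-(methoxymethoxy)-3,5-di(prop-2-en-1-yl)benzaldehyde | COCOc1c(CC=C)cc(C=O)cc1CC=C | intermediate
5 | 1-(2,4-dihydroxyphenyl)ethan-1-one (2,4-dihydroxyacetophenone) | CC(=O)c1ccc(O)cc1O | starting material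
6 | 3-bromoprop-1-ene (allyl bromide) | C=CCBr | starting material
7 | 1-[2-hydroxy-4-(prop-2-en-1-yloxy)phenyl]ethan-1-one | CC(=O)c1ccc(OCC=C)cc1O | intermediate
8 | 1-[2,4-dihydroxy-3-(prop-2-en-1-yl)phenyl]ethan-1-one | CC(=O)c1ccc(O)c(CC=C)c1O | intermediate
9 | 1-[2,4-bis(methoxymethoxy)-3-(prop-2-en-1-yl)phenyl]ethan-1-one | CC(=O)c1ccc(OCOC)c(CC=C)c1OCOC | intermediate
10 | (2E)-1-[2,4-bis(methoxymethoxy)-3-(prop-2-en-1-yl)phenyl]-3-[4-(methoxymethoxy)-3,5-di(prop-2-en-1-yl)phenyl]prop-2-en-1-one | O=C(/C=C/c1cc(CC=C)c(OCOC)c(CC=C)c1)c1ccc(OCOC)c(CC=C)c1OCOC | intermediate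
11 | [(2R,3S)-3-[4-(methoxymethoxy)-3,5-di(prop-2-en-1-yl)phenyl]oxiran-2-yl][2,4-bis(methoxymethoxy)-3-(prop-2-en-1-yl)phenyl]methanone | O=C([C@@H]1O[C@H]1c1cc(CC=C)c(OCOC)c(CC=C)c1)c1ccc(OCOC)c(CC=C)c1OCOC | intermediate
12 | [(2R,3S)-3-[4-(methoxymethoxy)-3,5-di(prop-2-en-1-yl)phenyl]oxiran-2-yl][2-hydroxy-4-(methoxymethoxy)-3-(prop-2-en-1-yl)phenyl]methanone | O=C([C@@H]1O[C@H]1c1cc(CC=C)c(OCOC)c(CC=C)c1)c1ccc(OCOC)c(CC=C)c1O | intermediate
13 | (2R,3R)-3-hydroxy-7-(methoxymethoxy)-2-[4-(methoxymethoxy)-3,5-di(prop-2-en-1-yl)phenyl]-8-(prop-2-en-1-yl)-2,3-dihydro-4H-chromen-4-one | C=CCc1cc([C@H]2Oc3c(ccc(OCOC)c3CC=C)C(=O)[C@@H]2O)cc(CC=C)c1OCOC | intermediate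
14 | (2R,3R)-3,7-dihydroxy-2-[4-hydroxy-3,5-di(prop-2-en-1-yl)phenyl]-8-(prop-2-en-1-yl)-2,3-dihydro-4H-chromen-4-one | C=CCc1cc([C@H]2Oc3c(ccc(O)c3CC=C)C(=O)[C@@H]2O)cc(CC=C)c1O | intermediate
15 | (2R,3R)-7-acetoxy-2-[4-acetoxy-3,5-di(prop-2-en-1-yl)phenyl]-3-hydroxy-8-(prop-2-en-1-yl)-2,3-dihydro-4H-chromen-4-one | C=CCc1cc([C@H]2Oc3c(ccc(OC(C)=O)c3CC=C)C(=O)[C@@H]2O)cc(CC=C)c1OC(C)=O | intermediate
16 | (2R,3R)-7-acetoxy-2-[4-acetoxy-3,5-bis(3-methylbut-2-en-1-yl)phenyl]-3-hydroxy-8-(3-methylbut-2-en-1-yl)-2,3-dihydro-4H-chromen-4-one | CC(C)=CCc1cc([C@H]2Oc3c(ccc(OC(C)=O)c3CC=C(C)C)C(=O)[C@@H]2O)cc(CC=C(C)C)c1OC(C)=O | intermediate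
17 | (2R,3R)-3,7-dihydroxy-2-[4-hydroxy-3,5-bis(3-methylbut-2-en-1-yl)phenyl]-8-(3-methylbut-2-en-1-yl)-2,3-dihydro-4H-chromen-4-one | CC(C)=CCc1cc([C@H]2Oc3c(ccc(O)c3CC=C(C)C)C(=O)[C@@H]2O)cc(CC=C(C)C)c1O | target

**Totals**
Total steps: 11. Longest linear sequence: 9 steps (steps 3 to 11, from 2,4-dihydroxyacetophenone 5); the ring B branch (steps 1 and 2) joins at step 6.

**Three steps most likely to fail**

Step 8 (global acid MOM cleavage and cyclisation). Methanol or chloride can open the electron-rich benzylic epoxide before the ortho-phenol is free, and over-ionisation at the benzylic carbon erodes the trans:cis ratio. Fallback: separate ring closure from phenol unmasking. Setting out from 11, only the carbonyl-chelated ortho-MOM group is removed with a small charge of mild acid (p-TsOH·H2O, MeOH–THF, rt). The ring closes and 13 is isolated and purified with both remaining phenols still masked. The two remaining MOM ethers are then cleaved by Lewis acid/thiol transacetalisation instead of Brønsted acid (ZnBr2, n-PrSH, CH2Cl2, 0 °C, minutes), which comes back to the route at 14. No new compound is needed.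

Step 10 (threefold cross-metathesis). The free α-ketol can chelate the ruthenium alkylidene or generate ruthenium hydrides, which stall the third exchange or isomerise allyl to propenyl groups and give inseparable mixed products. Fallback: mask the C3 hydroxyl for the metathesis. Setting out from 15, silylation (Et3SiCl, imidazole, DMF, 0 °C) gives (2R,3R)-7-acetoxy-2-[4-acetoxy-3,5-di(prop-2-en-1-yl)phenyl]-8-(prop-2-en-1-yl)-3-[(triethylsilyl)oxy]-2,3-dihydro-4H-chromen-4-one F1. Cross-metathesis with 2-methylbut-2-ene (same second-generation Grubbs catalyst, CH2Cl2, 40 °C) gives (2R,3R)-7-acetoxy-2-[4-acetoxy-3,5-bis(3-methylbut-2-en-1-yl)phenyl]-8-(3-methylbut-2-en-1-yl)-3-[(triethylsilyl)oxy]-2,3-dihydro-4H-chromen-4-one F2. Desilylation (HF·pyridine, THF, 0 °C; aryl acetates and prenyl groups survive) comes back to the route at 16.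

Step 11 (enzymatic deacetylation). The 4'-acetate is flanked by two prenyl groups and may not fit the alcohol-binding pocket of the lipase. Fallback: move the ester away from the hindered phenol by using esterase-labile acetoxymethyl ethers in place of acetates. Setting out from 14, alkylation of the two phenols (bromomethyl acetate, i-Pr2NEt, MeCN, 0 °C to rt) gives (2R,3R)-7-(acetoxymethoxy)-2-[4-(acetoxymethoxy)-3,5-di(prop-2-en-1-yl)phenyl]-3-hydroxy-8-(prop-2-en-1-yl)-2,3-dihydro-4H-chromen-4-one F3. Cross-metathesis with 2-methylbut-2-ene as in step 10 gives (2R,3R)-7-(acetoxymethoxy)-2-[4-(acetoxymethoxy)-3,5-bis(3-methylbut-2-en-1-yl)phenyl]-3-hydroxy-8-(3-methylbut-2-en-1-yl)-2,3-dihydro-4H-chromen-4-one F4. The same lipase with n-BuOH then cleaves the unhindered remote acetates, and the resulting hemiacetals lose formaldehyde at neutral pH, which comes back to the route at 17.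

**Further compounds**
F0 | step 8 | none | none
F1 | step 10 | (2R,3R)-7-acetoxy-2-[4-acetoxy-3,5-di(prop-2-en-1-yl)phenyl]-8-(prop-2-en-1-yl)-3-[(triethylsilyl)oxy]-2,3-dihydro-4H-chromen-4-one | C=CCc1cc([C@H]2Oc3c(ccc(OC(C)=O)c3CC=C)C(=O)[C@@H]2O[Si](CC)(CC)CC)cc(CC=C)c1OC(C)=O
F2 | step 10 | (2R,3R)-7-acetoxy-2-[4-acetoxy-3,5-bis(3-methylbut-2-en-1-yl)phenyl]-8-(3-methylbut-2-en-1-yl)-3-[(triethylsilyl)oxy]-2,3-dihydro-4H-chromen-4-one | CC(C)=CCc1cc([C@H]2Oc3c(ccc(OC(C)=O)c3CC=C(C)C)C(=O)[C@@H]2O[Si](CC)(CC)CC)cc(CC=C(C)C)c1OC(C)=O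
F3 | step 11 | (2R,3R)-7-(acetoxymethoxy)-2-[4-(acetoxymethoxy)-3,5-di(prop-2-en-1-yl)phenyl]-3-hydroxy-8-(prop-2-en-1-yl)-2,3-dihydro-4H-chromen-4-one | C=CCc1cc([C@H]2Oc3c(ccc(OCOC(C)=O)c3CC=C)C(=O)[C@@H]2O)cc(CC=C)c1OCOC(C)=O
F4 | step 11 | (2R,3R)-7-(acetoxymethoxy)-2-[4-(acetoxymethoxy)-3,5-bis(3-methylbut-2-en-1-yl)phenyl]-3-hydroxy-8-(3-methylbut-2-en-1-yl)-2,3-dihydro-4H-chromen-4-one | CC(C)=CCc1cc([C@H]2Oc3c(ccc(OCOC(C)=O)c3CC=C(C)C)C(=O)[C@@H]2O)cc(CC=C(C)C)c1OCOC(C)=O
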